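## Retrosynthetic overview
1. 30 ⇒ 28 by a last-step Markovnikov radical hydration of Δ5 (5α-OH). 28 ⇒ 26 by building the oxirane on the hindered face through closure of a bromolactol.
2. Key disconnection: C13–C14 of 26. Both carbons are α-carbons of a 1,4-dicarbonyl (succinate) unit. C13 is the donor (butenolide furanolate) and C14 is an α-halo ester used as a polarity-reversed a2/enolonium synthon. This one bond closes ring C and makes the spiro centre.
3. 24 ⇒ 19 + 22 (C11–C13, hydroboration/B-alkyl Suzuki, sets C9). 19 ⇒ 15 (C8–C14, Ireland–Claisen of the C11 chloroacetate, sets C8).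
4. 15 ⇒ 10 (C7 oxidation, hydride reduction) ⇒ 7 + 8 (ester-tethered intramolecular Diels–Alder, ring B and C10) ⇒ 1 (ring A).
5. Ring order: A (from 1) → B (Diels–Alder) → D (attached as butenolide) → C (key step) → oxirane.

Assumption (numbering convention): C1–C10 is the decalin, with gem-dimethyl on C4 and angular methyl on C10. C11 sits on C9, C14 on C8, and C17 is the carboxyl carbon on C14. Ring D is C13–C12(=O)–O–C16–C15. α is the face opposite the C10 methyl. The given SMILES is taken as the absolute configuration.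

## Route

Step 1
Reactants: 1 2-methylcyclohexane-1,3-dione
Product: 2 3-isobutoxy-2-methylcyclohex-2-en-1-one
Conditions: i-BuOH, p-TsOH·H2O (cat.), PhMe, reflux, Dean–Stark
Reagents that add atoms: isobutanol CC(C)CO
Why: Acid-catalysed vinylogous ester formation masks the future C1 carbonyl and leaves a single enolisable α'-position, and no stereocentre is formed.

Step 2
Reactants: 2 3-isobutoxy-2-methylcyclohex-2-en-1-one
Product: 4 3-isobutoxy-2,6,6-trimethylcyclohex-2-en-1-one, via monomethyl enone 3 (not isolated)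
Conditions: LiN(i-Pr)2, THF, −78 °C, MeI; second portion LiN(i-Pr)2 then MeI in the same flask, −78 → 0 °C
Reagents that add atoms: iodomethane CI
Why: Stork–Danheiser kinetic α'-enolate alkylation run twice installs the C4 gem-dimethyl group, because the vinylogous ester can enolise only at this carbon.

Step 3
Reactants: 4 3-isobutoxy-2,6,6-trimethylcyclohex-2-en-1-one
Product: 6 2,4,4-trimethyl-3-vinylcyclohex-2-en-1-one, via vinyl carbinol 5 (not isolated)
Conditions: CH2=CHMgBr, THF, 0 °C → rt; then 1 M HCl
Reagents that add atoms: vinylmagnesium bromide C=C[Mg]Br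
Why: Stork–Danheiser 1,2-addition followed by acidic enone transposition puts the C6–C7 vinyl group on C5 and unmasks the C1 ketone.

Step 4
Reactants: 6 2,4,4-trimethyl-3-vinylcyclohex-2-en-1-one
Product: 7 (S)-2,4,4-trimethyl-3-vinylcyclohex-2-en-1-ol
Conditions: (R)-2-methyl-CBS-oxazaborolidine (C18H20BNO, 10 mol%), BH3·SMe2, THF, −20 °C; MeOH
Reagents that add atoms: none
Why: In this Corey–Bakshi–Shibata reduction the α-methyl alkenyl side acts as the large group, so the (R)-catalyst gives the (S)-carbinol (C1), the only reagent-controlled stereocentre, from which all others are relayed.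

Step 5
Reactants: 7 (S)-2,4,4-trimethyl-3-vinylcyclohex-2-en-1-ol; 8 propiolic acid
Product: 10 diene lactone (Δ5 and Δ8(9) diene; C9–C11(=O)–O–C1 γ-lactone on the α face; 10β-methyl), via propiolate ester 9 (not isolated)
Conditions: DCC, 4-(dimethylamino)pyridine (5 mol%), CH2Cl2, −20 °C; filter; PhMe, 110 °C
Reagents that add atoms: none
Why: Steglich esterification is followed by an ester-tethered intramolecular Diels–Alder reaction in which the three-atom tether forces the alkyne onto the diene face carrying the C1 oxygen, so C9–C10 forms cis to C1–O and fixes the quaternary C10 (methyl β) while closing ring B.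

Step 6
Reactants: 10 diene lactone
Product: 11 7-oxo dienone lactone
Conditions: CrO3, 3,5-dimethylpyrazole, CH2Cl2, −20 °C
Reagents that add atoms: chromium trioxide O=[Cr](=O)=O
Why: Allylic oxidation attacks the only allylic methylene, the doubly allylic C7, and ring B cannot aromatise because C10 is quaternary.

Step 7
Reactants: 11 7-oxo dienone lactone
Product: 12 triol (1α-OH; 7β-OH; C11H2OH on C9; Δ5 and Δ8(9))
Conditions: i-Bu2AlH (6 equiv), CH2Cl2, −78 → 0 °C; aq. KNaC4H4O6
Reagents that add atoms: none
Why: This 1,2-selective hydride reduction opens the unsaturated lactone to the allylic diol and attacks the flat dienone carbonyl from the α face opposite the C10 methyl, giving the 7β-alcohol.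

Step 8
Reactants: 12 triol; 13 chloroacetyl chloride
Product: 15 1α,7β-diacetate 11-chloroacetate, via mono chloroacetate 14 (not isolated)
Conditions: ClCH2COCl (1.0 equiv), 2,4,6-collidine, CH2Cl2, −78 °C; then Ac2O, Et3N, 4-(dimethylamino)pyridine (cat.), 0 °C → rt
Reagents that add atoms: acetic anhydride CC(=O)OC(C)=O
Why: In this chemoselective acylation the unhindered primary allylic hydroxyl takes the one equivalent of acid chloride, and the two secondary hydroxyls then receive their final acetates in the same flask without touching any stereocentre.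

Step 9
Reactants: 15 1α,7β-diacetate 11-chloroacetate
Product: 19 methyl 2-chloro-2-(1α,7β-diacetoxy-4,4,10β-trimethyl-9-methylene-Δ5-octalin-8α-yl)acetate (8β-H; C14 epimers), via ketene silyl acetal 16 (not isolated), via trimethylsilyl ester 17 (not isolated), via chloro acid 18 (not isolated)
Conditions: LiN(SiMe3)2 (1.15 equiv), Me3SiCl, THF, −95 → 60 °C; 0.5 M HCl; then Me3SiCHN2, PhMe/MeOH, 0 °C
Reagents that add atoms: (trimethylsilyl)diazomethane C[Si](C)(C)C=[N+]=[N-]; chlorotrimethylsilane C[Si](C)(C)Cl (silicon stays only in 16 and 17)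
Why: In this Ireland–Claisen rearrangement the chloroacetate is several pK units more acidic than the acetates and is enolised selectively, and the [3,3] shift delivers C14 to C8 on the α face, anti to the adjacent 7β-acetate and the C10 methyl (8β-H), while moving the alkene to C9=C11 and placing the halogen on C14.

Step 10
Reactants: 20 furan-2(5H)-one
Product: 22 3-bromofuran-2(5H)-one, via dibromolactone 21 (not isolated)
Conditions: Br2, CH2Cl2, 40 °C; then Et3N, 0 °C
Reagents that add atoms: bromine BrBr
Why: Bromine addition is followed by E1cB-type dehydrobromination, in which the acidic α-hydrogen leaves together with the β-bromide, so only the α-bromobutenolide forms.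

Step 11
Reactants: 19 methyl chloro ester with 9-methylene group; 22 3-bromofuran-2(5H)-one
Product: 24 butenolide chloro ester (as 19 but 9α-H and C9β–CH2–(2-oxo-2,5-dihydrofuran-3-yl)), via alkyl borane 23 (not isolated)
Conditions: 9-BBN, THF, 60 °C; then 22, Pd(dppf)Cl2 (10 mol%), AsPh3, aq. K3PO4, DMF, rt
Reagents that add atoms: 9-borabicyclo[3.3.1]nonane B1C2CCCC1CCC2 (boron unit stays only in 23)
Why: In this hydroboration/B-alkyl Suzuki–Miyaura coupling 9-BBN touches only the 1,1-disubstituted alkene and approaches from the α face opposite the adjacent angular methyl (the behaviour of 17-methylene steroids), so hydrogen lands on C9α and C11 becomes equatorial, and the sp3–sp2 coupling then makes C11–C13.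

Step 12
Reactants: 24 butenolide chloro ester
Product: 26 spiro enol lactone (ring C closed; 14β-CO2Me; C12 α; C15 β; C15=C16), via iodo ester 25 (not isolated)
Conditions: Cs2CO3 (1.5 equiv), NaI (0.3 equiv), 4 Å MS, MeCN, 0 °C → rt
Reagents that add atoms: sodium iodide [Na+].[I-] (iodine stays only in 25)
Why: Proposed new method: Cs2CO3 removes only the acidic γ-proton of the butenolide (acetates and methyl ester stay untouched) to give an aromatic 2-furanolate whose C13 is a natural α-carbon donor, while C14, also a natural α-carbon donor, has been turned by its halogen into an acceptor (a2, enolonium-equivalent synthon), so a 5-exo-tet SN2 alkylation joins two normally nucleophilic carbons and creates the dissonant succinate bond, ring C and the spiro centre at once; attack through C16 would need a bridged seven-membered ring, iodide exchange epimerises C14 faster than ring closure (dynamic kinetic resolution) so both epimers pass through the transition state with CO2Me pseudo-equatorial (β, trans to C7) and the bulky C12–OCs edge of the furanolate turned away from it (C12 α, C15 β); the closest known reactions are C3-alkylation of butenolide dienolates with alkyl halides and the enolate/α-halo ester synthesis of succinates.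

Step 13
Reactants: 26 spiro enol lactone
Product: 28 5-deoxy-5,6-didehydrospirocaesalmin (15,16-oxirane on the C14 side), via bromolactol 27 (not isolated)
Conditions: NBS (1.05 equiv), H2O (5 equiv), THF, −20 °C; then Ag2O, 4 Å MS, 0 °C → rt, dark
Reagents that add atoms: water O; N-bromosuccinimide O=C1CCC(=O)N1Br (bromine stays only in 27)
Why: Proposed new method: electrophilic bromine adds to C15 of the enol ester from the open C11 side (the C14 side is covered by the cis CO2Me), water caps C16, and the lactol oxygen lying anti to bromine displaces it (3-exo-tet, Ag2O as halophile and mild base), so the oxirane ends on the hindered C14 side that direct epoxidation would miss; C16 equilibrates through the open aldehyde acid so only the anti lactol is drained, and Δ5 is a spectator because it is deactivated by the allylic acetate and anti opening of its bromonium ion would have to pass between the 4β- and 10β-methyl groups; the closest known reaction is the halohydrin route from glycals to 1,2-anhydrosugars.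

Step 14
Reactants: 28 5-deoxy-5,6-didehydrospirocaesalmin
Product: 30 spirocaesalmin, via hydroperoxide 29 (not isolated)
Conditions: Co(acac)2 (20 mol%), PhSiH3, O2 (1 atm), THF, rt; then PPh3
Reagents that add atoms: dioxygen O=O
Why: In this Mukaiyama hydration (metal-hydride hydrogen-atom transfer) hydrogen adds to C6 of the only remaining alkene and the tertiary C5 radical is trapped by O2 from the α face, because the β face is closed by the 4β- and 10β-methyl groups, giving the trans-decalin 5α-hydroperoxide that PPh3 reduces to the 5α-alcohol under neutral, alcohol-free conditions.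

## Compound list
1 | 2-methylcyclohexane-1,3-dione | CC1C(=O)CCCC1=O | starting material
2 | 3-isobutoxy-2-methylcyclohex-2-en-1-one | CC(C)COC1=C(C)C(=O)CCC1 | intermediate
3 | 3-isobutoxy-2,6-dimethylcyclohex-2-en-1-one (racemic) | CC(C)COC1=C(C)C(=O)C(C)CC1 | intermediate
4 | 3-isobutoxy-2,6,6-trimethylcyclohex-2-en-1-one | CC(C)COC1=C(C)C(=O)C(C)(C)CC1 | intermediate
5 | 3-isobutoxy-2,6,6-trimethyl-1-vinylcyclohex-2-en-1-ol (racemic) | CC(C)COC1=C(C)C(O)(C=C)C(C)(C)CC1 | intermediate
6 | 2,4,4-trimethyl-3-vinylcyclohex-2-en-1-one | CC1=C(C=C)C(C)(C)CCC1=O | intermediate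
7 | (S)-2,4,4-trimethyl-3-vinylcyclohex-2-en-1-ol | O[C@H]1CCC(C)(C)C(C=C)=C1C | intermediate
8 | propiolic acid | C#CC(=O)O | starting material
9 | (S)-2,4,4-trimethyl-3-vinylcyclohex-2-en-1-yl propiolate | C#CC(=O)O[C@H]1CCC(C)(C)C(C=C)=C1C | intermediate
10 | diene lactone: Δ5,Δ8(9)-diene, 4,4,10β-trimethyl, C9–C11(=O)–O–C1α γ-lactone | O=C1O[C@H]2CCC(C)(C)C3=CCC=C1[C@@]23C | intermediate
11 | 7-oxo dienone lactone | O=C1O[C@H]2CCC(C)(C)C3=CC(=O)C=C1[C@@]23C | intermediate
12 | triol: 1α-OH, 7β-OH, 9-CH2OH, Δ5,Δ8(9) | OCC1=C[C@@H](O)C=C2C(C)(C)CC[C@H](O)[C@]12C | intermediate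
13 | chloroacetyl chloride | ClCC(Cl)=O | starting material
14 | 11-O-chloroacetyl 1α,7β-diol | O=C(CCl)OCC1=C[C@@H](O)C=C2C(C)(C)CC[C@H](O)[C@]12C | intermediate
15 | 1α,7β-diacetate 11-chloroacetate | O=C(CCl)OCC1=C[C@@H](OC(C)=O)C=C2C(C)(C)CC[C@H](OC(C)=O)[C@]12C | intermediate
16 | O-trimethylsilyl chloroketene acetal of 15 | C[Si](C)(C)OC(=CCl)OCC1=C[C@@H](OC(C)=O)C=C2C(C)(C)CC[C@H](OC(C)=O)[C@]12C | intermediate
17 | trimethylsilyl ester of the rearranged chloro acid (8β-H, 9-methylene) | C[Si](C)(C)OC(=O)C(Cl)[C@@H]1[C@@H](OC(C)=O)C=C2C(C)(C)CC[C@H](OC(C)=O)[C@]2(C)C1=C | intermediate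
18 | rearranged chloro acid (8β-H, 9-methylene, C14 epimers) | OC(=O)C(Cl)[C@@H]1[C@@H](OC(C)=O)C=C2C(C)(C)CC[C@H](OC(C)=O)[C@]2(C)C1=C | intermediate
19 | methyl chloro ester (8β-H, 9-methylene, Δ5, 1α,7β-diacetate, C14 epimers) | COC(=O)C(Cl)[C@@H]1[C@@H](OC(C)=O)C=C2C(C)(C)CC[C@H](OC(C)=O)[C@]2(C)C1=C | intermediate
20 | furan-2(5H)-one | O=C1C=CCO1 | starting material
21 | trans-3,4-dibromodihydrofuran-2(3H)-one (racemic, one enantiomer drawn) | O=C1OC[C@@H](Br)[C@@H]1Br | intermediate
22 | 3-bromofuran-2(5H)-one | O=C1OCC=C1Br | intermediate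
23 | C11-(9-borabicyclo[3.3.1]nonan-9-yl) borane, 9α-H | COC(=O)C(Cl)[C@@H]1[C@@H](OC(C)=O)C=C2C(C)(C)CC[C@H](OC(C)=O)[C@]2(C)[C@H]1CB3C4CCCC3CCC4 | intermediate
24 | butenolide chloro ester, 9α-H, C11H2 bonded to C3 of 2(5H)-furanone | COC(=O)C(Cl)[C@@H]1[C@@H](OC(C)=O)C=C2C(C)(C)CC[C@H](OC(C)=O)[C@]2(C)[C@H]1CC3=CCOC3=O | intermediate
25 | butenolide iodo ester (C14 epimers in exchange) | COC(=O)C(I)[C@@H]1[C@@H](OC(C)=O)C=C2C(C)(C)CC[C@H](OC(C)=O)[C@]2(C)[C@H]1CC3=CCOC3=O | intermediate
26 | spiro enol lactone (14β-CO2Me, C12 α, C15 β, Δ5, Δ15) | COC(=O)[C@H]1[C@@H]2[C@@H](OC(C)=O)C=C3C(C)(C)CC[C@H](OC(C)=O)[C@]3(C)[C@H]2C[C@]12C(=O)OC=C2 | intermediate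
27 | 15-bromo-16-hydroxy lactol (Br on the C11 side, OH anti) | COC(=O)[C@H]1[C@@H]2[C@@H](OC(C)=O)C=C3C(C)(C)CC[C@H](OC(C)=O)[C@]3(C)[C@H]2C[C@]12C(=O)O[C@H](O)[C@H]2Br | intermediate
28 | 5-deoxy-5,6-didehydrospirocaesalmin | COC(=O)[C@H]1[C@@H]2[C@@H](OC(C)=O)C=C3C(C)(C)CC[C@H](OC(C)=O)[C@]3(C)[C@H]2C[C@]12C(=O)O[C@@H]1O[C@@H]12 | intermediate
29 | spirocaesalmin 5α-hydroperoxide | COC(=O)[C@H]1[C@@H]2[C@@H](OC(C)=O)C[C@@]3(OO)C(C)(C)CC[C@H](OC(C)=O)[C@]3(C)[C@H]2C[C@]12C(=O)O[C@@H]1O[C@@H]12 | intermediate
30 | spirocaesalmin (1α-OAc, 5α-OH, 7β-OAc, 8β-H, 9α-H, 14β-CO2Me) | COC(=O)[C@H]1[C@@H]2[C@@H](OC(C)=O)C[C@@]3(O)C(C)(C)CC[C@H](OC(C)=O)[C@]3(C)[C@H]2C[C@]12C(=O)O[C@@H]1O[C@@H]12 | target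

## Step count and risks
Total step count: 14. Longest linear sequence: 13 (steps 1–9 and 11–14).

**Step 11.** The risks are the face selectivity at C9 and coupling next to an α-chloro ester and an allylic acetate.
- The fallback sets out from 19 and comes back at 24.
- Borane 23, as either C9 epimer, is oxidised with NaBO3·4H2O to the primary alcohol F1.
- Dess–Martin periodinane followed by Et3N on silica gives the equilibrated equatorial 9α-H aldehyde F2. C9 is now α to a carbonyl group, so it is set thermodynamically rather than by reagent approach.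
- Wittig olefination with 3-(triphenylphosphoranylidene)dihydrofuran-2(3H)-one gives the (E)-alkylidene lactone F3.
- RhCl3·3H2O in warm EtOH moves the double bond into the lactone ring to give 24.

**Step 12.** The risks are E2 loss of hydrogen halide to the C8=C14 enoate, or Michael-initiated cyclopropanation by the chloro ester enolate, in place of spiro-alkylation.
- The fallback sets out from 24 and comes back at 26.
- i-Pr3SiOTf/Et3N converts the butenolide into the 2-silyloxyfuran F4.
- Visible-light photoredox catalysis (Ir(ppy)3, NaI, MeCN) turns the carbon–halogen bond into an electrophilic α-ester radical.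
- This radical adds 5-exo to C13 of the electron-rich furan. Oxidation of the dioxy-stabilised C12 radical and loss of the silyl group give 26 without any base.

**Step 13.** The risks are β-lactone formation, epimerisation of the α-bromo aldehyde, and hydrolysis in place of oxirane closure.
- The fallback sets out from 26 and comes back at 28.
- Mild hydrolysis (H2O, THF, cat. Et3N) opens the enol lactone to the aldehyde acid F5.
- Catalyst-controlled enamine α-chlorination (NCS with the matched enantiomer of 2,5-diphenylpyrrolidine) gives the α-chloro aldehyde acid F6 with chlorine on the C11 side, independent of substrate bias.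
- Ag2O with 4 Å MS in CH2Cl2 then closes lactol and oxirane to give 28.

## Further compounds
F1 | step 11 | primary alcohol (C11H2OH on C9, C9 epimers) | COC(=O)C(Cl)[C@@H]1[C@@H](OC(C)=O)C=C2C(C)(C)CC[C@H](OC(C)=O)[C@]2(C)C1CO
F2 | step 11 | equatorial 9α-H aldehyde | COC(=O)C(Cl)[C@@H]1[C@@H](OC(C)=O)C=C2C(C)(C)CC[C@H](OC(C)=O)[C@]2(C)[C@H]1C=O
F3 | step 11 | (E)-alkylidene lactone | COC(=O)C(Cl)[C@@H]1[C@@H](OC(C)=O)C=C2C(C)(C)CC[C@H](OC(C)=O)[C@]2(C)[C@H]1/C=C3\CCOC3=O
F4 | step 12 | 2-(triisopropylsilyloxy)furan | COC(=O)C(Cl)[C@@H]1[C@@H](OC(C)=O)C=C2C(C)(C)CC[C@H](OC(C)=O)[C@]2(C)[C@H]1Cc3ccoc3O[Si](C(C)C)(C(C)C)C(C)C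
F5 | step 13 | aldehyde acid | COC(=O)[C@H]1[C@@H]2[C@@H](OC(C)=O)C=C3C(C)(C)CC[C@H](OC(C)=O)[C@]3(C)[C@H]2C[C@]1(CC=O)C(O)=O
F6 | step 13 | α-chloro aldehyde acid | COC(=O)[C@H]1[C@@H]2[C@@H](OC(C)=O)C=C3C(C)(C)CC[C@H](OC(C)=O)[C@]3(C)[C@H]2C[C@]1([C@H](Cl)C=O)C(O)=O
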